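All runs stem from a simulated flask for an exercise, noise included.

At early times the rate of making target is easy to read, and the first thing to watch is how quickly it fades.

in all of them: starting material 12 mM; second substrate 15.6 mM
- north: free enzyme 1.4 µM; added ligand 4.2 µM; run made earlier
- north-east: free enzyme 1.4 µM; added ligand 9.3 µM; run made earlier
- south-west: free enzyme 2.8 µM; added ligand 6.2 µM; run made earlier
- flask: free enzyme 1.4 µM; added ligand 6.2 µM

| run | time / d | target / % | starting material / % |
|---|---|---|---|
| north | 0.625 | 5.5 | 94.5 |
| north | 1.25 | 9.6 | 90.2 |
| north | 2.08 | 13.9 | 86.2 |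
| north | 3.00 | 16.7 | 83.8 |
| north | 4.00 | 18.0 | 83.6 |
| north | 5.00 | 17.8 | 82.6 |
| north-east | 0.250 | 2.4 | 97.8 |
| north-east | 0.833 | 5.7 | 94.4 |
| north-east | 1.25 | 7.9 | 92.6 |
| north-east | 2.08 | 11.1 | 89.2 |
| north-east | 3.00 | 13.5 | 86.4 |
| north-east | 4.00 | 14.2 | 85.7 |
| north-east | 5.00 | 14.6 | 85.2 |
| south-west | 1.04 | 15.8 | 84.6 |
| south-west | 2.08 | 24.2 | 75.6 |
| south-west | 3.00 | 27.1 | 73.0 |
| south-west | 4.00 | 28.0 | 71.6 |
| south-west | 5.00 | 28.7 | 71.3 |

(standard deviation of a reading: 0.3 percentage points)

- apparent order in free enzyme when 5.0% of the starting material are converted (percent change of the rate of making target for one percent more free enzyme charged)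
- apparent order in second substrate when 5.0% of the starting material are converted (percent change of the rate of making target for one percent more second substrate charged)

In the north run the mean rate over the first 1.25 d is 0.922 mM/d, and from there to 3.00 d it is 0.487 mM/d. Treat the run as a decaying signal. The midpoints lie 1.50 d apart, which gives the slowing rate, the fractional loss of rate per day, 0.425 /d.

Starting material still stands at 82.6% in north at 5.00 d. South-west has nearly stopped by 4.00 d as well, at 28.0% of target against 18.0% in north, so I take the slowing as a clock that runs by time, not by conversion.

Added ligand costs a factor 0.823 between north and north-east at 1.25 d, where north-east holds less target than north. Interpolated on a log scale, the flask keeps 0.909 of the north rate. That is 0.838 mM/d, and it puts 5.0% conversion near 0.625 d. South-west's first rate, 1.82 mM/d, is twice that, so I take the rate at equal times to follow c(free enzyme).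

At equal conversion, though, doubled enzyme arrives in half the time, having lost less to the clock. So my order in free enzyme, with t the time to that conversion, is 1 + s·t, or 1.27. Steady slowing from the start would add up to 2.57 mM of target, yet the last readings of north and north-east bracket about 1.93 mM, which is less than that, so I expect the slowing to steepen later. No run varies second substrate, so I have no reading of that order.

The forecast gives 1.3 and 0.5, the latter “a guess for partial saturation”.

The flask gives 1.2 for free enzyme and 0.30 for second substrate.

    starting material + free enzyme ⇌ first complex (K = 94.0 /M, k = 3.77 × 10⁵ /M/h)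
    first complex → loaded enzyme + first product (k = 126 /h)
    second substrate + loaded enzyme ⇌ second complex (K = 35.0 /M, k = 1.08 × 10⁶ /M/h)
    second complex → free enzyme + target (k = 357 /h)
    second substrate → decomposed reagent (k = 0.0373 /h)
    free enzyme + added ligand ⇌ idle complex (K = 3.00 × 10⁵ /M, k = 47100 /M/h)

At 0.600 d, with starting material at 95.0%, second substrate stands at 55.5% of its charge, and 6.34 mM of decomposed reagent has formed. Second substrate is the limiting reagent in the flask, down to 0.0855% at 6.00 d. Put the flask's own time to 5.0%, 0.596 d, into your rule with the slowing rate 0.425 /d, and the order in free enzyme comes to 1.25, against 1.2 in the flask.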